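## Retrosynthetic overview
1. Ring C is the only ring that has to be made. It is opened at O1–C2, which leads back by cyclodehydration to 1-(6-hydroxy-2,3-dimethoxyphenyl)-3-(3,4,5-trimethoxyphenyl)propane-1,3-dione.
2. The key disconnection is C3–C4. The formyl carbon of 6-hydroxy-2,3-dimethoxybenzaldehyde acts as an acyl anion equivalent (a phenoxide-chelated acyl–rhodium species). C3 arrives as an electrophilic α-oxo carbenoid released from an aroyl sulfoxonium ylide.
3. The salicylaldehyde comes from 3,4-dimethoxyphenol through its MOM ether, by ortho-lithiation and formylation at the carbon between the two oxygens.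
4. The ylide comes from 3,4,5-trimethoxybenzoyl chloride and dimethylsulfoxonium methylide.
5. Rings A and B are bought intact. Ring C is closed last, in the same flask as the key C–C bond.

Assumption: the target SMILES has no stereocentre and no stereogenic double bond. The compound is achiral, so "single enantiomer" calls for no stereocontrol.

## Route

Step 1
Reactants: 1 3,4-dimethoxyphenol
Product: 2 1,2-dimethoxy-4-(methoxymethoxy)benzene
Conditions: NaH (1.2 equiv), MOMCl (1.2 equiv), DMF, 0 °C to rt
Reagents that add atoms: chloromethyl methyl ether (MOMCl), COCCl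
Why: Williamson-type O-alkylation of the sodium phenoxide with the reactive α-chloro ether masks the acidic O–H and installs the directing group for step 2; no stereocentre is formed.

Step 2
Reactants: 2 1,2-dimethoxy-4-(methoxymethoxy)benzene
Product: 5 6-hydroxy-2,3-dimethoxybenzaldehyde, via aryllithium 3 (not isolated), via MOM-protected aldehyde 4 (not isolated)
Conditions: n-BuLi (1.2 equiv), THF, 0 °C to rt; DMF (2 equiv), 0 °C to rt; then 3 M aq HCl, 50 °C
Reagents that add atoms: N,N-dimethylformamide, CN(C)C=O; n-butyllithium, [Li]CCCC (its lithium stands only in 3)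
Why: In this directed ortho-metalation the OMOM and neighbouring OMe groups jointly direct n-BuLi to the one C–H between them, DMF formylates the aryllithium, and aqueous acid collapses the hemiaminal and hydrolyses the MOM acetal while the aryl methyl ethers stay untouched.

Step 3
Reactants: 6 3,4,5-trimethoxybenzoyl chloride
Product: 7 dimethylsulfoxonium 2-oxo-2-(3,4,5-trimethoxyphenyl)ethylide
Conditions: Me3S(O)I (3 equiv), KOt-Bu (3 equiv), THF, reflux 2 h; then 6, 0 °C to rt
Reagents that add atoms: trimethylsulfoxonium iodide, C[S+](C)(C)=O.[I-]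
Why: This is C-acylation of the Corey–Chaykovsky methylide by the acid chloride, after which a second equivalent of methylide removes the now acidic α-proton to give the bench-stable carbonyl-stabilised ylide.

Step 4 (key step)
Reactants: 5 6-hydroxy-2,3-dimethoxybenzaldehyde; 7 dimethylsulfoxonium 2-oxo-2-(3,4,5-trimethoxyphenyl)ethylide (1.5 equiv)
Product: 9 5,6-dimethoxy-2-(3,4,5-trimethoxyphenyl)-4H-chromen-4-one (cerosilin B), via 1,3-diketone 8 (not isolated)
Conditions: [Cp*RhCl2]2 (4 mol %), AgSbF6 (16 mol %), CsOAc (50 mol %), PivOH (1 equiv), DCE, 100 °C, N2; then p-TsOH·H2O (20 mol %), 100 °C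
Reagents that add atoms: none
Why: In this known trivalent-rhodium-catalysed salicylaldehyde/sulfoxonium ylide annulation, phenoxide-directed formyl C–H activation turns the normally electrophilic aldehyde carbon of 5 into a five-membered acyl–rhodium chelate (a catalytic acyl anion equivalent), which migrates onto the electrophilic α-oxo rhodium carbene formed from 7 by loss of DMSO, protodemetalation gives 8, and acid-catalysed cyclodehydration closes ring C without forming a stereocentre.

## Compound list
1 | 3,4-dimethoxyphenol | COc1ccc(O)cc1OC | starting material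
2 | 1,2-dimethoxy-4-(methoxymethoxy)benzene | COCOc1ccc(OC)c(OC)c1 | intermediate
3 | [2,3-dimethoxy-6-(methoxymethoxy)phenyl]lithium (in situ) | [Li]c1c(OC)c(OC)ccc1OCOC | intermediate
4 | 2,3-dimethoxy-6-(methoxymethoxy)benzaldehyde (in situ) | COCOc1ccc(OC)c(OC)c1C=O | intermediate
5 | 6-hydroxy-2,3-dimethoxybenzaldehyde | COc1ccc(O)c(C=O)c1OC | intermediate
6 | 3,4,5-trimethoxybenzoyl chloride | COc1cc(C(=O)Cl)cc(OC)c1OC | starting material
7 | dimethylsulfoxonium 2-oxo-2-(3,4,5-trimethoxyphenyl)ethylide | COc1cc(C(=O)C=S(C)(C)=O)cc(OC)c1OC | intermediate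
8 | 1-(6-hydroxy-2,3-dimethoxyphenyl)-3-(3,4,5-trimethoxyphenyl)propane-1,3-dione (in situ) | COc1ccc(O)c(C(=O)CC(=O)c2cc(OC)c(OC)c(OC)c2)c1OC | intermediate
9 | 5,6-dimethoxy-2-(3,4,5-trimethoxyphenyl)-4H-chromen-4-one (cerosilin B, achiral) | COc1cc(-c2cc(=O)c3c(OC)c(OC)ccc3o2)cc(OC)c1OC | target

## Step count and risks
Total steps: 4. Longest linear sequence: 3 (1 → 2 → 5 → 9). The branch 6 → 7 is one step.

**Step 4 (most at risk).**
- The formyl group sits between two ortho substituents, which can slow the C–H metalation.
- The carbene can insert into the phenol O–H, which leads on to a 2-aroylbenzofuran.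
- Ylide 7 can couple with itself.

The fallback sets out from 5 and comes back at 9. Compound 5 is used in a chelation-assisted alkyne hydroacylation with commercial 5-ethynyl-1,2,3-trimethoxybenzene (C#Cc1cc(OC)c(OC)c(OC)c1). The conditions are [RhCl(cod)]2 (monovalent rhodium), dppf and Na2CO3 in toluene at reflux. The formyl carbon is again delivered as a metal-bound acyl donor, this time to the terminal alkyne carbon. The product is (E)-1-(6-hydroxy-2,3-dimethoxyphenyl)-3-(3,4,5-trimethoxyphenyl)prop-2-en-1-one F1. Iodine (10 mol %) in DMSO at 130 °C then closes ring C by oxa-Michael addition and dehydrogenation to give 9.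

**Step 2.**
- Some lithiation may occur at the less hindered position ortho to OMOM, which would give the 2-hydroxy-4,5-dimethoxy isomer.
- The formaldehyde released on deprotection may attack the electron-rich phenol.

The fallback sets out from 1 and comes back at 5, and it replaces metalation by a blocking-group strategy. NBS in MeCN at 0 °C brominates the open ortho/para-activated position to give 2-bromo-4,5-dimethoxyphenol F2. Magnesium-mediated ortho-formylation (MgCl2, Et3N, paraformaldehyde, MeCN, reflux) can then only strike the remaining ortho carbon, which gives 3-bromo-2-hydroxy-5,6-dimethoxybenzaldehyde F3. Hydrogenolysis (H2 1 atm, Pd/C, NaOAc, EtOAc) removes the bromine and gives 5.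

**Step 3.**
- The ylide may be acylated twice.
- The acid chloride may hydrolyse.
- The methylide may form incompletely.

The fallback sets out from 6 and comes back at 8. Compound 6 is treated with trimethylsilyldiazomethane (2 equiv) in MeCN/THF at 0 °C to give 2-diazo-1-(3,4,5-trimethoxyphenyl)ethan-1-one F4. This compound replaces 7 under the step 4 catalyst. It reaches the same rhodium carbene by loss of nitrogen, and so the diketone 8 and then 9.

## Further compounds
F1 | step 4 | (E)-1-(6-hydroxy-2,3-dimethoxyphenyl)-3-(3,4,5-trimethoxyphenyl)prop-2-en-1-one | COc1ccc(O)c(C(=O)/C=C/c2cc(OC)c(OC)c(OC)c2)c1OC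
F2 | step 2 | 2-bromo-4,5-dimethoxyphenol | COc1cc(O)c(Br)cc1OC
F3 | step 2 | 3-bromo-2-hydroxy-5,6-dimethoxybenzaldehyde | COc1cc(Br)c(O)c(C=O)c1OC
F4 | step 3 | 2-diazo-1-(3,4,5-trimethoxyphenyl)ethan-1-one | COc1cc(C(=O)C=[N+]=[N-])cc(OC)c1OC
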